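The numbers in the tables are simulated for an exercise; noise was put on by code.

Before trusting any fitted constants, I wanted one I could read by hand. The flasks and questions were these.

| flask | starting material | coupling partner | second substrate | remark | time |
|---|---|---|---|---|---|
| eta | 0.050 M | 0.055 M | 0.050 M | run made earlier |  |
| alpha | 0.050 M | 0.028 M | 0.050 M | run made earlier |  |
| epsilon | 0.050 M | 0.041 M | 0.050 M | run made earlier |  |
| north-east | 0.050 M | 0.0550 M | 0.0500 M | everything together in a closed stirred flask, run for 12 h | 12 h |
| south-west | 0.050 M | 0.0550 M | 0.0500 M | one stirred flow tank at steady state, fed with the mixture as stated, mean residence time 12 h |  |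
| south-east | 0.050 M | 0.0550 M | 0.0500 M (fed, over 12.0 h) | all but second substrate at the start; second substrate goes in evenly over 12.0 h, the run ends at 12 h | 12 h |
| south | 0.050 M (fed, over 12.0 h) | 0.0550 M | 0.0500 M | a stirred flask in which starting material is dosed at a steady rate over 12.0 h without added volume, worked up at 12 h | 12 h |

| run | time / h | target / % |
|---|---|---|
| eta | 1.00 | 8.7 |
| eta | 1.50 | 11.3 |
| eta | 2.50 | 13.3 |
| eta | 4.00 | 14.3 |
| eta | 8.00 | 12.0 |
| eta | 12.0 | 9.1 |
| alpha | 1.00 | 4.8 |
| alpha | 3.00 | 7.4 |
| alpha | 5.00 | 6.5 |
| alpha | 8.00 | 4.4 |
| alpha | 12.0 | 2.6 |
| alpha | 15.0 | 2.6 |
| epsilon | 1.00 | 7.2 |
| epsilon | 3.00 | 10.7 |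
| epsilon | 5.00 | 10.9 |
| epsilon | 8.00 | 8.2 |
| epsilon | 12.0 | 5.4 |
| epsilon | 15.0 | 4.2 |

(standard deviation of a reading: 0.3 percentage points)

- a species is counted by the starting material in it: one side product counts as two
- the stated concentrations are those of everything mixed, before any reaction; amounts are the same in each set-up
- what may be going on: second substrate + coupling partner -> second product; coupling partner -> decomposed reagent; starting material + target -> side product; starting material + coupling partner -> target
- the feed brings no volume worth counting
- the earlier runs were made in a closed, stirred flask

- the set-up with the highest amount of target at the outlet or at the end, in percent of the starting material put in ("none" if the first two lie within 2 percentage points) (north-east / south-west / south-east / south / none)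
- amount of target at the outlet or at the end, in percent of the starting material put in, north-east
- amount of target at the outlet or at the end, in percent of the starting material put in, south-west
- amount of target at the outlet or at the end, in percent of the starting material put in, south-east
- amount of target at the outlet or at the end, in percent of the starting material put in, south

The puzzle stood in eta: 0.055 M of coupling partner on 0.050 M of starting material, an excess, yet target read 14.3 % at 4.00 h and 9.1 % at 12.0 h.

I solved the late end first. Alpha had the lowest charge of partner, so I took its fall from 5.00 h to 12.0 h as nearly bare loss of target to starting material, a pseudo-first-order decay at 0.131 h⁻¹, a half-life of 5.30 h. Dividing by [starting material] as charged gave the erosion constant, the target lost per hour per unit of target and of [starting material], read as 2.62 M⁻¹ h⁻¹.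

Then I joined the ends. Near eta's highest reading, making about equalled erosion, so, taking alpha's decay for eta with the same charge of starting material, I estimated making there at about 21.5 % of eta's first-hour gain. The charged excess did not keep making ahead of erosion after 4.00 h: target read 12.0 % at 8.00 h.

The forecast said 9.1 % for north-east, 8 % for south-west, 12 % for south-east and 4 % for south, best south-east: “Dosing the second substrate spares the coupling partner early”.

The flasks gave, in the same order, 9.01 %, 8.75 %, 18.1 % and 4.75 %, best south-east, which stood 6.1 percentage points above its forecast.

    second substrate + coupling partner → second product (k = 8.40 M⁻¹ h⁻¹)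
    coupling partner → decomposed reagent (k = 0.0810 h⁻¹)
    starting material + target → side product (k = 3.10 M⁻¹ h⁻¹)
    starting material + coupling partner → target (k = 2.40 M⁻¹ h⁻¹)

In south-east, second substrate consumed coupling partner as it came in while target formed, and starting material stood at 41.4 % of its charge at 12 h, where the erosion constant gives target a half-life of 12.8 h. In south-west, [starting material] held at 0.0344 M over a mean residence of 12 h, so the constant lets 48.0 % of the target made leave uneroded, while the outlet's target, set against itself plus the target held in side product (half of that product's count), comes to 43.9 %.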